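**Retrosynthetic overview**
1. The ten-membered carbocycle (nine-membered oxacycle) is closed last at C4–C5 by a Nozaki–Hiyama–Kishi addition of the C4 vinyl bromide to the C5 aldehyde of 23.
2. The cis-fused α-methylene-γ-lactone (C6, C7, C11–C13) comes from an indium Barbier allylation/lactonisation (C6–C7) of the (Z)-allyl bromide 18, made from the C7 aldehyde 15 by a Morita–Baylis–Hillman reaction.
3. The 3(2H)-furanone ring (O, C10, C1, C2, C3) arises by two-atom ring expansion of the epoxide ring (O, C10, C1) of 10. This works because C1 is both the anomeric carbon of a temporary dihydrofuran ring (C8–O–C1; it gives oxocarbenium assistance and, on hydrolysis, the C1 ketone and the C8 hydroxyl) and the carbon that carries the C2≡C3 alkyne, which accepts the epoxide oxygen.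
4. Epoxide 10 comes from (R)-lactone 5 and bromoenyne 4 through the cyclic enol ether 9 (both C10 epimers converge) and a DMDO epoxidation directed by C8.
5. Order of ring formation: temporary oxolane/dihydrofuran, then epoxide, then furanone, then γ-lactone, then ten-membered ring.

Key step: step 8

Remark: 1,1-dibromoethene (1) is taken as a purchasable, stabilised reagent; metalated forms of numbered compounds (enolate, acetylide, organoindium, organochromium) are treated as transient and carry no number. Atom labels C1–C15 are germacrane numbering.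

**Step 1**
Reactants: 1 1,1-dibromoethene; 2 ethynyl(trimethyl)silane
Product: 3 (3-bromobut-3-en-1-yn-1-yl)(trimethyl)silane
Conditions: 1 (3 equiv), Pd(PPh3)4 (cat.), CuI (cat.), i-Pr2NH, THF, 0 °C to rt
Reagents that add atoms: none
Why: Sonogashira coupling; with the gem-dibromide in excess the first C–Br bond couples and the more hindered 2-bromo-1,3-enyne product reacts more slowly, so mono-alkynylation should prevail.

**Step 2**
Reactants: 3 (3-bromobut-3-en-1-yn-1-yl)(trimethyl)silane
Product: 4 2-bromobut-1-en-3-yne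
Conditions: K2CO3 (cat.), MeOH, 0 °C; extracted into pentane and used as a dried solution
Reagents that add atoms: none
Why: Base-catalysed methanolysis of the alkynyl C–Si bond (protodesilylation) leaves the vinyl bromide untouched, and the volatile enyne is carried on in solution.

**Step 3**
Reactants: 5 (5R)-5-(hydroxymethyl)oxolan-2-one
Product: 6 (5R)-5-({[tert-butyl(diphenyl)silyl]oxy}methyl)oxolan-2-one
Conditions: TBDPSCl, imidazole, DMF, 0 °C to rt
Reagents that add atoms: tert-butyl(chloro)diphenylsilane, CC(C)(C)[Si](Cl)(c1ccccc1)c1ccccc1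
Why: Standard silylation of the primary alcohol; the bulky silyl ether later shields one face of the five-membered ring and the stereocentre (future C8) is untouched.

**Step 4**
Reactants: 6 (5R)-5-({[tert-butyl(diphenyl)silyl]oxy}methyl)oxolan-2-one
Product: 7 (5R)-5-({[tert-butyl(diphenyl)silyl]oxy}methyl)-3-methyloxolan-2-one (mixture of C3 epimers)
Conditions: LiN(i-Pr)2, THF, −78 °C; then MeI, −78 to −40 °C
Reagents that add atoms: iodomethane, CI
Why: Lactone enolate alkylation; the configuration at C3 (future C10) does not matter because this carbon becomes sp2 in step 6, so both epimers are carried on.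

**Step 5**
Reactants: 7 (5R)-5-({[tert-butyl(diphenyl)silyl]oxy}methyl)-3-methyloxolan-2-one; 4 2-bromobut-1-en-3-yne
Product: 8 (5R)-2-(3-bromobut-3-en-1-yn-1-yl)-5-({[tert-butyl(diphenyl)silyl]oxy}methyl)-3-methyloxolan-2-ol (isomer mixture at C2/C3, in equilibrium with the open-chain hydroxy ynone)
Conditions: 4, LiN(SiMe3)2, THF, −78 °C; then 7, −78 °C; AcOH quench at −78 °C
Reagents that add atoms: none
Why: 1,2-Addition of a lithium acetylide to a γ-lactone stops at the lithium hemiketal at −78 °C, so one alkynyl group is introduced, and the amide base removes the alkyne proton far faster than it attacks the vinyl bromide.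

**Step 6**
Reactants: 8 (5R)-2-(3-bromobut-3-en-1-yn-1-yl)-5-({[tert-butyl(diphenyl)silyl]oxy}methyl)-3-methyloxolan-2-ol
Product: 9 (2R)-5-(3-bromobut-3-en-1-yn-1-yl)-2-({[tert-butyl(diphenyl)silyl]oxy}methyl)-4-methyl-2,3-dihydrofuran
Conditions: PPTS (cat.), 4 Å molecular sieves, benzene, 60 °C
Reagents that add atoms: none
Why: Acid-catalysed cyclodehydration through the C1 oxocarbenium ion, which can lose a proton only from C10 (C2 is sp), should give one conjugated enol ether from all isomers of 8 (stereoconvergent) without touching the C8–O bond.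

**Step 7**
Reactants: 9 (2R)-5-(3-bromobut-3-en-1-yn-1-yl)-2-({[tert-butyl(diphenyl)silyl]oxy}methyl)-4-methyl-2,3-dihydrofuran
Product: 10 (1S,3R,5S)-1-(3-bromobut-3-en-1-yn-1-yl)-3-({[tert-butyl(diphenyl)silyl]oxy}methyl)-5-methyl-2,6-dioxabicyclo[3.1.0]hexane
Conditions: DMDO (acetone solution), CH2Cl2, −78 to −40 °C; volatiles removed cold, used crude
Reagents that add atoms: dimethyldioxirane, CC1(C)OO1
Why: Epoxidation of the electron-rich enol ether (the bromoenyne alkene and the alkyne are far less nucleophilic) should occur on the ring face anti to the C8 silyloxymethyl group, as in glycal epoxidation, setting C10 (S); the anomeric carbon C1 is necessarily cis-fused.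

**Step 8**
Reactants: 10 (1S,3R,5S)-1-(3-bromobut-3-en-1-yn-1-yl)-3-({[tert-butyl(diphenyl)silyl]oxy}methyl)-5-methyl-2,6-dioxabicyclo[3.1.0]hexane
Product: 12 (2S)-5-(1-bromoethenyl)-2-[(2R)-3-{[tert-butyl(diphenyl)silyl]oxy}-2-hydroxypropyl]-2-methylfuran-3(2H)-one, via dihydroxy ynone 11 (not isolated)
Conditions: Ph3PAuNTf2 (5 mol %), H2O (3 equiv), THF, −20 °C to rt
Reagents that add atoms: water, O
Why: Proposed new method: a hydrative ring expansion of a 1-alkynyl anomeric epoxide under cationic monovalent gold, in which the ring oxygen on C8 assists C1–O(epoxide) heterolysis to an oxocarbenium ion, water is captured at C1, the hemiketal collapses to the C1 ketone and the free C8 hydroxyl (ynone 11), and the C10 oxygen that was the epoxide oxygen then adds to the gold-activated C2≡C3 bond at C3 with protodeauration, so that the three-membered ring O–C10–C1 grows by C2 and C3 into the furanone. The closest known reaction types are the hydrolysis of enol-ether (glycal, Rubottom-type) epoxides to α-hydroxy ketones, the gold-catalysed cycloisomerisation of α′-hydroxy ynones to 3(2H)-furanones, and the gold-catalysed isomerisation of alkynyl oxiranes to furans. The furanone ring closes in the 5-endo-dig mode. No stereocentre is created: C10 keeps the configuration set in step 7 because its C–O bond is never broken, and C8 is untouched. The step needs chemoselection between the tertiary C10 hydroxyl and the released secondary C8 hydroxyl, which ring size secures (5-endo-dig against 7-endo-dig, lactol formation at C1 being reversible), and it needs water to attack C1 and not C10, which the oxocarbenium stabilisation by the ring oxygen secures.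

**Step 9**
Reactants: 12 (2S)-5-(1-bromoethenyl)-2-[(2R)-3-{[tert-butyl(diphenyl)silyl]oxy}-2-hydroxypropyl]-2-methylfuran-3(2H)-one
Product: 13 (2R)-1-[(2S)-5-(1-bromoethenyl)-2-methyl-3-oxo-2,3-dihydrofuran-2-yl]-3-{[tert-butyl(diphenyl)silyl]oxy}propan-2-yl 2-methylpropanoate
Conditions: i-PrCOCl, pyridine, DMAP (cat.), CH2Cl2, 0 °C to rt
Reagents that add atoms: 2-methylpropanoyl chloride, CC(C)C(=O)Cl
Why: DMAP-catalysed acylation of the only free hydroxyl installs the C8 isobutyrate of the target.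

**Step 10**
Reactants: 13 (2R)-1-[(2S)-5-(1-bromoethenyl)-2-methyl-3-oxo-2,3-dihydrofuran-2-yl]-3-{[tert-butyl(diphenyl)silyl]oxy}propan-2-yl 2-methylpropanoate
Product: 14 (2R)-1-[(2S)-5-(1-bromoethenyl)-2-methyl-3-oxo-2,3-dihydrofuran-2-yl]-3-hydroxypropan-2-yl 2-methylpropanoate
Conditions: HF·pyridine, pyridine, THF, 0 °C to rt
Reagents that add atoms: none
Why: Fluoride cleavage of the primary silyl ether under buffered acidic conditions, chosen to suppress 1,2-migration of the neighbouring isobutyrate.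

**Step 11**
Reactants: 14 (2R)-1-[(2S)-5-(1-bromoethenyl)-2-methyl-3-oxo-2,3-dihydrofuran-2-yl]-3-hydroxypropan-2-yl 2-methylpropanoate
Product: 15 (2R)-1-[(2S)-5-(1-bromoethenyl)-2-methyl-3-oxo-2,3-dihydrofuran-2-yl]-3-oxopropan-2-yl 2-methylpropanoate
Conditions: Dess–Martin periodinane, CH2Cl2, 0 °C to rt; used at once
Reagents that add atoms: none
Why: Dess–Martin oxidation under non-basic conditions should give the α-acyloxy aldehyde (C7) without epimerising C8.

**Step 12**
Reactants: 15 (2R)-1-[(2S)-5-(1-bromoethenyl)-2-methyl-3-oxo-2,3-dihydrofuran-2-yl]-3-oxopropan-2-yl 2-methylpropanoate; 16 methyl prop-2-enoate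
Product: 17 methyl (4R)-5-[(2S)-5-(1-bromoethenyl)-2-methyl-3-oxo-2,3-dihydrofuran-2-yl]-3-hydroxy-2-methylidene-4-[(2-methylpropanoyl)oxy]pentanoate (mixture of C3 epimers)
Conditions: 16 (excess), DABCO (cat.), MeOH, rt
Reagents that add atoms: none
Why: Morita–Baylis–Hillman reaction of the activated α-acyloxy aldehyde forms the C7–C11 bond; the new carbinol centre is removed in step 13, so its configuration is irrelevant.

**Step 13**
Reactants: 17 methyl (4R)-5-[(2S)-5-(1-bromoethenyl)-2-methyl-3-oxo-2,3-dihydrofuran-2-yl]-3-hydroxy-2-methylidene-4-[(2-methylpropanoyl)oxy]pentanoate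
Product: 18 methyl (2Z,4R)-2-(bromomethyl)-5-[(2S)-5-(1-bromoethenyl)-2-methyl-3-oxo-2,3-dihydrofuran-2-yl]-4-[(2-methylpropanoyl)oxy]pent-2-enoate
Conditions: NBS, Me2S, CH2Cl2, −20 °C (reagent preformed); then 17, 0 °C to rt
Reagents that add atoms: N-bromosuccinimide, O=C1CCC(=O)N1Br
Why: Corey–Kim-type activation of the allylic alcohol and SN2′ attack of bromide should give the thermodynamically preferred (Z)-2-(bromomethyl)enoate from both carbinol epimers, and preforming the bromosulfonium reagent keeps free NBS away from the furanone.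

**Step 14**
Reactants: 18 methyl (2Z,4R)-2-(bromomethyl)-5-[(2S)-5-(1-bromoethenyl)-2-methyl-3-oxo-2,3-dihydrofuran-2-yl]-4-[(2-methylpropanoyl)oxy]pent-2-enoate; 19 {[tert-butyl(dimethyl)silyl]oxy}acetaldehyde
Product: 22 (1R)-2-[(2S)-5-(1-bromoethenyl)-2-methyl-3-oxo-2,3-dihydrofuran-2-yl]-1-[(2R,3R)-2-(hydroxymethyl)-4-methylidene-5-oxooxolan-3-yl]ethyl 2-methylpropanoate, via syn-hydroxy ester 20 (not isolated), via silyl lactone 21 (not isolated)
Conditions: indium powder (In), 19 (2 equiv), THF/H2O, rt; then HCl (cat.), THF/H2O, rt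
Reagents that add atoms: none
Why: Indium Barbier allylation: the (Z)-allylindium should react at its γ-carbon (C7) through a chair transition state to give the syn adduct (hence the cis-lactone), on the C7 face anti to the C9 chain of the C8 centre held by allylic 1,3-strain (the isobutyrate can also coordinate indium), setting C6 and C7; acid then closes the γ-lactone and removes the silyl group.

**Step 15**
Reactants: 22 (1R)-2-[(2S)-5-(1-bromoethenyl)-2-methyl-3-oxo-2,3-dihydrofuran-2-yl]-1-[(2R,3R)-2-(hydroxymethyl)-4-methylidene-5-oxooxolan-3-yl]ethyl 2-methylpropanoate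
Product: 23 (1R)-2-[(2S)-5-(1-bromoethenyl)-2-methyl-3-oxo-2,3-dihydrofuran-2-yl]-1-[(2R,3R)-2-formyl-4-methylidene-5-oxooxolan-3-yl]ethyl 2-methylpropanoate
Conditions: Dess–Martin periodinane, CH2Cl2, 0 °C; used at once
Reagents that add atoms: none
Why: Dess–Martin oxidation of the only free (primary) hydroxyl gives the C5 aldehyde under conditions that should not epimerise C6.

**Step 16**
Reactants: 23 (1R)-2-[(2S)-5-(1-bromoethenyl)-2-methyl-3-oxo-2,3-dihydrofuran-2-yl]-1-[(2R,3R)-2-formyl-4-methylidene-5-oxooxolan-3-yl]ethyl 2-methylpropanoate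
Product: 24 (5S,6R,7R,8R,10S)-5-hydroxy-8-isobutyryloxy-1-oxo-3,10-epoxygermacra-2,4(15),11(13)-trien-12,6-olide (CNP0384113.2)
Conditions: CrCl2 (excess), NiCl2 (cat.), DMSO/THF, rt, high dilution (slow addition of 23)
Reagents that add atoms: none
Why: Nozaki–Hiyama–Kishi ring closure: zerovalent nickel inserts into the activated C4–Br bond and the alkenylchromium formed by transmetalation adds only to the aldehyde, closing the nine-membered oxacycle as the 2-methylene-1-ol (a ring size with precedent for this reaction), and Felkin–Anh addition anti to the C6–O bond should give the 5,6-anti (5S) alcohol.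

**Compound list**
1 | 1,1-dibromoethene | C=C(Br)Br | starting material
2 | ethynyl(trimethyl)silane | C#C[Si](C)(C)C | starting material
3 | (3-bromobut-3-en-1-yn-1-yl)(trimethyl)silane | C=C(Br)C#C[Si](C)(C)C | intermediate
4 | 2-bromobut-1-en-3-yne | C=C(Br)C#C | intermediate
5 | (5R)-5-(hydroxymethyl)oxolan-2-one | OC[C@H]1CCC(=O)O1 | starting material
6 | (5R)-5-({[tert-butyl(diphenyl)silyl]oxy}methyl)oxolan-2-one | CC(C)(C)[Si](OC[C@H]1CCC(=O)O1)(c1ccccc1)c1ccccc1 | intermediate
7 | (5R)-5-({[tert-butyl(diphenyl)silyl]oxy}methyl)-3-methyloxolan-2-one, C3 epimer mixture | CC1C[C@H](CO[Si](C(C)(C)C)(c2ccccc2)c2ccccc2)OC1=O | intermediate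
8 | (5R)-2-(3-bromobut-3-en-1-yn-1-yl)-5-({[tert-butyl(diphenyl)silyl]oxy}methyl)-3-methyloxolan-2-ol, isomer mixture at C2/C3 | CC1C[C@H](CO[Si](C(C)(C)C)(c2ccccc2)c2ccccc2)OC1(O)C#CC(Br)=C | intermediate
9 | (2R)-5-(3-bromobut-3-en-1-yn-1-yl)-2-({[tert-butyl(diphenyl)silyl]oxy}methyl)-4-methyl-2,3-dihydrofuran | CC1=C(C#CC(Br)=C)O[C@@H](CO[Si](C(C)(C)C)(c2ccccc2)c2ccccc2)C1 | intermediate
10 | (1S,3R,5S)-1-(3-bromobut-3-en-1-yn-1-yl)-3-({[tert-butyl(diphenyl)silyl]oxy}methyl)-5-methyl-2,6-dioxabicyclo[3.1.0]hexane | C[C@]12C[C@H](CO[Si](C(C)(C)C)(c3ccccc3)c3ccccc3)O[C@@]1(C#CC(Br)=C)O2 | intermediate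
11 | (6S,8R)-2-bromo-9-{[tert-butyl(diphenyl)silyl]oxy}-6,8-dihydroxy-6-methylnon-1-en-3-yn-5-one | CC(C)(C)[Si](OC[C@H](O)C[C@](C)(O)C(=O)C#CC(Br)=C)(c1ccccc1)c1ccccc1 | intermediate
12 | (2S)-5-(1-bromoethenyl)-2-[(2R)-3-{[tert-butyl(diphenyl)silyl]oxy}-2-hydroxypropyl]-2-methylfuran-3(2H)-one | CC(C)(C)[Si](OC[C@H](O)C[C@]1(C)OC(=CC1=O)C(Br)=C)(c1ccccc1)c1ccccc1 | intermediate
13 | (2R)-1-[(2S)-5-(1-bromoethenyl)-2-methyl-3-oxo-2,3-dihydrofuran-2-yl]-3-{[tert-butyl(diphenyl)silyl]oxy}propan-2-yl 2-methylpropanoate | CC(C)(C)[Si](OC[C@H](OC(=O)C(C)C)C[C@]1(C)OC(=CC1=O)C(Br)=C)(c1ccccc1)c1ccccc1 | intermediate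
14 | (2R)-1-[(2S)-5-(1-bromoethenyl)-2-methyl-3-oxo-2,3-dihydrofuran-2-yl]-3-hydroxypropan-2-yl 2-methylpropanoate | OC[C@H](OC(=O)C(C)C)C[C@]1(C)OC(=CC1=O)C(Br)=C | intermediate
15 | (2R)-1-[(2S)-5-(1-bromoethenyl)-2-methyl-3-oxo-2,3-dihydrofuran-2-yl]-3-oxopropan-2-yl 2-methylpropanoate | O=C[C@H](OC(=O)C(C)C)C[C@]1(C)OC(=CC1=O)C(Br)=C | intermediate
16 | methyl prop-2-enoate | C=CC(=O)OC | starting material
17 | methyl (4R)-5-[(2S)-5-(1-bromoethenyl)-2-methyl-3-oxo-2,3-dihydrofuran-2-yl]-3-hydroxy-2-methylidene-4-[(2-methylpropanoyl)oxy]pentanoate, C3 epimer mixture | C=C(C(=O)OC)C(O)[C@H](OC(=O)C(C)C)C[C@]1(C)OC(=CC1=O)C(Br)=C | intermediate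
18 | methyl (2Z,4R)-2-(bromomethyl)-5-[(2S)-5-(1-bromoethenyl)-2-methyl-3-oxo-2,3-dihydrofuran-2-yl]-4-[(2-methylpropanoyl)oxy]pent-2-enoate | COC(=O)/C(CBr)=C/[C@H](OC(=O)C(C)C)C[C@]1(C)OC(=CC1=O)C(Br)=C | intermediate
19 | {[tert-butyl(dimethyl)silyl]oxy}acetaldehyde | CC(C)(C)[Si](C)(C)OCC=O | starting material
20 | methyl (3S,4R)-3-{(1R)-2-[(2S)-5-(1-bromoethenyl)-2-methyl-3-oxo-2,3-dihydrofuran-2-yl]-1-[(2-methylpropanoyl)oxy]ethyl}-5-{[tert-butyl(dimethyl)silyl]oxy}-4-hydroxy-2-methylidenepentanoate | CC(C)(C)[Si](C)(C)OC[C@H](O)[C@H](C(=C)C(=O)OC)[C@H](OC(=O)C(C)C)C[C@]1(C)OC(=CC1=O)C(Br)=C | intermediate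
21 | (1R)-2-[(2S)-5-(1-bromoethenyl)-2-methyl-3-oxo-2,3-dihydrofuran-2-yl]-1-[(2R,3R)-2-({[tert-butyl(dimethyl)silyl]oxy}methyl)-4-methylidene-5-oxooxolan-3-yl]ethyl 2-methylpropanoate | C=C1C(=O)O[C@@H](CO[Si](C)(C)C(C)(C)C)[C@H]1[C@H](OC(=O)C(C)C)C[C@]1(C)OC(=CC1=O)C(Br)=C | intermediate
22 | (1R)-2-[(2S)-5-(1-bromoethenyl)-2-methyl-3-oxo-2,3-dihydrofuran-2-yl]-1-[(2R,3R)-2-(hydroxymethyl)-4-methylidene-5-oxooxolan-3-yl]ethyl 2-methylpropanoate | C=C1C(=O)O[C@@H](CO)[C@H]1[C@H](OC(=O)C(C)C)C[C@]1(C)OC(=CC1=O)C(Br)=C | intermediate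
23 | (1R)-2-[(2S)-5-(1-bromoethenyl)-2-methyl-3-oxo-2,3-dihydrofuran-2-yl]-1-[(2R,3R)-2-formyl-4-methylidene-5-oxooxolan-3-yl]ethyl 2-methylpropanoate | C=C1C(=O)O[C@@H](C=O)[C@H]1[C@H](OC(=O)C(C)C)C[C@]1(C)OC(=CC1=O)C(Br)=C | intermediate
24 | (5S,6R,7R,8R,10S)-5-hydroxy-8-isobutyryloxy-1-oxo-3,10-epoxygermacra-2,4(15),11(13)-trien-12,6-olide (CNP0384113.2) | C=C1C(=O)O[C@@H]2[C@H]1[C@H](OC(=O)C(C)C)C[C@]1(C)OC(=CC1=O)C(=C)[C@@H]2O | target

Total step count: 16. Longest linear sequence: 14 steps (5 to 24, steps 3–16).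

**Steps most likely to fail**

1. Step 8 (proposed new method). The anomeric epoxide may open without oxygen transfer to C3: alkyne hydration, a 1,2-shift to C1, or water capture at C10 with loss of configuration. The fallback uses known chemistry only; it sets out from 7 and returns to the route at 12. The potassium enolate of 7 (KN(SiMe3)2, THF, −78 °C) is hydroxylated with 2-(phenylsulfonyl)-3-phenyloxaziridine on the face anti to the C5 substituent to give (3S,5R)-5-({[tert-butyl(diphenyl)silyl]oxy}methyl)-3-hydroxy-3-methyloxolan-2-one F1. The lithium acetylide of 4 (excess, −78 °C) then opens the lactone to the dihydroxy ynone 11, which is isolated this time. Compound 11 is cyclised 5-endo-dig to 12 with Ph3PAuNTf2 in THF or with Et2NH in EtOH.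

2. Step 14. Facial selectivity at C7 relative to the C8 centre may be poor, and syn selectivity may erode, in the allylindium addition. The fallback sets out from 18 and returns at 23, moving stereocontrol from the bromide to a sacrificial stereocentre in the aldehyde. Bromide 18 is coupled (In, THF/H2O) with (4S)-2,2-dimethyl-1,3-dioxolane-4-carbaldehyde in place of 19. The strong Felkin (anti) preference of this aldehyde fixes C6 and the chair transition state relays it to C7. Mild lactonisation (PPTS) gives (1R)-2-[(2S)-5-(1-bromoethenyl)-2-methyl-3-oxo-2,3-dihydrofuran-2-yl]-1-{(2R,3R)-2-[(4S)-2,2-dimethyl-1,3-dioxolan-4-yl]-4-methylidene-5-oxooxolan-3-yl}ethyl 2-methylpropanoate F2. Aqueous AcOH removes the acetonide to give (1R)-2-[(2S)-5-(1-bromoethenyl)-2-methyl-3-oxo-2,3-dihydrofuran-2-yl]-1-{(2R,3R)-2-[(1S)-1,2-dihydroxyethyl]-4-methylidene-5-oxooxolan-3-yl}ethyl 2-methylpropanoate F3, and NaIO4 cleaves the diol to aldehyde 23.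

3. Step 16. Facial selectivity at the C5 aldehyde may be poor in the medium-ring closure. The fallback sets out from 23 and returns at 24, setting C5 by ketone reduction instead of by C–C bond formation. The ring closure is run as in step 16 without regard to C5, giving 24 together with its C5 epimer (5R,6R,7R,8R,10S)-5-hydroxy-8-isobutyryloxy-1-oxo-3,10-epoxygermacra-2,4(15),11(13)-trien-12,6-olide F4. The mixture is oxidised with Dess–Martin periodinane to (6R,7R,8R,10S)-8-isobutyryloxy-1,5-dioxo-3,10-epoxygermacra-2,4(15),11(13)-trien-12,6-olide F5. This enone is reduced with (S)-2-methyl-CBS-oxazaborolidine and catecholborane at −78 °C, which with the C4 alkenyl group as the larger substituent should deliver the (5S) alcohol 24.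

**Further compounds**
F1 | step 8 | (3S,5R)-5-({[tert-butyl(diphenyl)silyl]oxy}methyl)-3-hydroxy-3-methyloxolan-2-one | C[C@]1(O)C[C@H](CO[Si](C(C)(C)C)(c2ccccc2)c2ccccc2)OC1=O
F2 | step 14 | (1R)-2-[(2S)-5-(1-bromoethenyl)-2-methyl-3-oxo-2,3-dihydrofuran-2-yl]-1-{(2R,3R)-2-[(4S)-2,2-dimethyl-1,3-dioxolan-4-yl]-4-methylidene-5-oxooxolan-3-yl}ethyl 2-methylpropanoate | C=C1C(=O)O[C@@H]([C@@H]2COC(C)(C)O2)[C@H]1[C@H](OC(=O)C(C)C)C[C@]1(C)OC(=CC1=O)C(Br)=C
F3 | step 14 | (1R)-2-[(2S)-5-(1-bromoethenyl)-2-methyl-3-oxo-2,3-dihydrofuran-2-yl]-1-{(2R,3R)-2-[(1S)-1,2-dihydroxyethyl]-4-methylidene-5-oxooxolan-3-yl}ethyl 2-methylpropanoate | C=C1C(=O)O[C@@H]([C@@H](O)CO)[C@H]1[C@H](OC(=O)C(C)C)C[C@]1(C)OC(=CC1=O)C(Br)=C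
F4 | step 16 | (5R,6R,7R,8R,10S)-5-hydroxy-8-isobutyryloxy-1-oxo-3,10-epoxygermacra-2,4(15),11(13)-trien-12,6-olide | C=C1C(=O)O[C@@H]2[C@H]1[C@H](OC(=O)C(C)C)C[C@]1(C)OC(=CC1=O)C(=C)[C@H]2O
F5 | step 16 | (6R,7R,8R,10S)-8-isobutyryloxy-1,5-dioxo-3,10-epoxygermacra-2,4(15),11(13)-trien-12,6-olide | C=C1C(=O)O[C@@H]2[C@H]1[C@H](OC(=O)C(C)C)C[C@]1(C)OC(=CC1=O)C(=C)C2=O
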